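**Assumption:** commercial silibinin (silybin A/B about 1:1, free of isosilybin) is used as bought. Its two dioxane stereocentres are erased in step 2, so the mixture converges.

**Labels:** flavanonol C-2/C-3; B-ring C-1′ to C-6′; lignan carbons Cα (aryl-bearing), Cβ, C-9 (CH2OH); guaiacyl phenol 4″-OH.

## Retrosynthetic overview
1. Target 6 comes from 5 by removing two phenolic acetates.
2. The key disconnection is C3–C3a of the dihydrobenzofuran (Cβ–C2′), made by 6π photocyclisation of aryl enol ether 4. O-3′ has only one H-bearing ortho carbon (C-2′), so the regiochemistry is fixed by structure.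
3. Enol ether 4 comes from 3 by cleaving Cβ–O4′ of a 1,4-benzodioxane. The target is a constitutional isomer (C25H22O10) of silybin, which already holds the O3′–Cα(aryl) bond and all 25 carbons.
4. Ring order: the A/C chromanone and B ring are bought with (2R,3R). The dioxane is opened, and the dihydrobenzofuran is the only ring formed.
5. The new C2/C3 centres are set under control of flavanonol C-2/C-3.

## Route

**Step 1**
Reactants: 1 silibinin (silybin A + B); 2 acetic anhydride
Product: 3, 7,4″-di-O-acetylsilybin A/B (3-OH, chelated 5-OH and 9-OH left free)
Conditions: Ac2O (2.2 equiv), K2CO3 (2.5 equiv), acetone, 0 °C, Ar, 1–2 h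
Reagents that add atoms: acetic anhydride, CC(=O)OC(C)=O
Why: Chemoselective phenoxide O-acylation. Only the two free phenoxides (7-O⁻, 4″-O⁻) acylate, the chelated 5-OH and the two aliphatic OH groups stay untouched, no stereocentre is affected, and Ar at 0 °C suppresses base/air oxidation to the flavonol.

**Step 2 (key step)**
Reactants: 3
Product: 5, 7,4″-di-O-acetate of the target, (2R,3S)-dihydrobenzofuran, formed via transient (E)-enol ether 4 (not isolated)
Conditions: thioxanthone (10 mol %), HSCH2CO2Me (20 mol %), 2,6-di-tert-butylpyridine (10 mol %), degassed DCE/PhCF3 1:1 (0.01 M), 405 nm LEDs, 45 °C, 24–36 h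
Reagents that add atoms: none (isomerisation)
Why: Proposed new method: a redox-neutral contractive photoisomerisation of a 2-aryl-1,4-benzodioxane to a 7-hydroxy-2,3-dihydrobenzofuran, in which
- (i) triplet thioxanthone converts the thiol into an electrophilic thiyl radical that abstracts the weakest and most hydridic C–H, the axial Cα–H (benzylic and α-aryloxy), while flavanonol H-2 is polarity-deactivated by the adjacent C-3(OH)–C-4(=O) ketol unit and by its electron-poor ring oxygen;
- (ii) the Cα radical undergoes β-scission of Cβ–O4′, and the aryloxyl radical takes H back from the thiol or ketyl to give 4, which is E because the equatorial CH2OH is antiperiplanar to O3′, so silybin A and B converge;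
- (iii) the same sensitiser (ET about 65 kcal/mol, above the α-aryloxystyrene triplet and below every other chromophore) drives a 6π heteroatom-directed photoarylation in which Cβ bonds to C-2′, and the carbonyl ylide rearomatises by suprafacial 1,4-H shift to Cα, this irreversible C–C formation draining the roughly thermoneutral ring opening;
- the trans relationship follows from conrotatory closure (H inside, CH2OH outside) plus the suprafacial H shift, and reversible thiyl HAT at the new H-2 corrects any cis isomer;
- the absolute sense follows because flavanonol H-2 eclipses the arene plane toward C-2′, so Cβ attacks the arene face bearing the small ring O-1 (anti to C-3) and the CH2OH swings to the opposite face, where it hydrogen-bonds to 3-OH in the non-H-bonding solvent, giving (2R,3S) with a predicted dr of about 4:1;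
- the aryl acetates (no base, λ > 400 nm so no photo-Fries), the chelated ketone and the free alcohols survive;
- the closest known reaction types are thiol-catalysed HAT at benzylic ethers, thiol-catalysed radical redox rearrangement of benzylidene acetals, Cα-radical β-O-4 fragmentation, and Schultz-type (direct or energy-transfer) photocyclisation of 2-aryloxyenones and N-aryl enamines.

**Step 3**
Reactants: 5
Product: 6, the target (CID 21589839)
Conditions: NH4OAc (10 equiv), MeOH/H2O 4:1, 25 °C, Ar, 6–12 h; reverse-phase chromatography removes the minor (2S,3R) diastereomer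
Reagents that add atoms: none
Why: Near-neutral acyl transfer from the aryl acetates (mild transesterification/aminolysis). At this pH flavanonol C-2/C-3 do not epimerise and the p-hydroxybenzyl aryl ether (C2–O1) does not open, so all four stereocentres are retained.

## Compound list
1 | Silibinin: (2R,3R)-3,5,7-trihydroxy-2-[(2R,3R)- and (2S,3S)-3-(4-hydroxy-3-methoxyphenyl)-2-(hydroxymethyl)-2,3-dihydro-1,4-benzodioxin-6-yl]chroman-4-one | COc1cc(ccc1O)[C@H]1Oc2cc(ccc2O[C@@H]1CO)[C@H]1Oc2cc(O)cc(O)c2C(=O)[C@@H]1O.COc1cc(ccc1O)[C@@H]1Oc2cc(ccc2O[C@H]1CO)[C@H]1Oc2cc(O)cc(O)c2C(=O)[C@@H]1O | starting material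

2 | Acetic anhydride | CC(=O)OC(C)=O | starting material (reagent)

3 | 7,4″-Di-O-acetylsilybin A/B | COc1cc(ccc1OC(C)=O)[C@H]1Oc2cc(ccc2O[C@@H]1CO)[C@H]1Oc2cc(OC(C)=O)cc(O)c2C(=O)[C@@H]1O.COc1cc(ccc1OC(C)=O)[C@@H]1Oc2cc(ccc2O[C@H]1CO)[C@H]1Oc2cc(OC(C)=O)cc(O)c2C(=O)[C@@H]1O | intermediate

4 | (E)-Enol ether: 4-[(E)-1-{5-[(2R,3R)-7-acetoxy-3,5-dihydroxy-4-oxochroman-2-yl]-2-hydroxyphenoxy}-3-hydroxyprop-1-enyl]-2-methoxyphenyl acetate | COc1cc(ccc1OC(C)=O)/C(Oc1cc(ccc1O)[C@H]1Oc2cc(OC(C)=O)cc(O)c2C(=O)[C@@H]1O)=C\CO | intermediate (transient, not isolated)

5 | (2R,3R)-7-Acetoxy-2-[(2R,3S)-2-(4-acetoxy-3-methoxyphenyl)-7-hydroxy-3-(hydroxymethyl)-2,3-dihydrobenzofuran-4-yl]-3,5-dihydroxychroman-4-one | COc1cc([C@@H]2Oc3c(O)ccc([C@H]4Oc5cc(OC(C)=O)cc(O)c5C(=O)[C@@H]4O)c3[C@H]2CO)ccc1OC(C)=O | intermediate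

6 | (2R,3R)-3,5,7-Trihydroxy-2-[(2R,3S)-7-hydroxy-2-(4-hydroxy-3-methoxyphenyl)-3-(hydroxymethyl)-2,3-dihydrobenzofuran-4-yl]chroman-4-one | COc1cc([C@@H]2Oc3c(O)ccc([C@H]4Oc5cc(O)cc(O)c5C(=O)[C@@H]4O)c3[C@H]2CO)ccc1O | target

## Summary
Total steps: 3. Longest linear sequence: 3.

**Steps most likely to fail**

1. **Step 2 (the proposed new step).**
   - Risks in the radical ring opening: back-HAT to the Cα radical if β-scission is slow or unfavourable, the phenolic product slowing the thiyl cycle, and partial H-2 epimerisation of the flavanonol.
   - Risks to transient 4: acid-triggered closure to the 1,3-benzodioxole ketal, and thiyl-mediated isomerisation of its allylic alcohol to an aldehyde.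
   - Risks in the photocyclisation: low quantum yield for closure at the hindered C-2′, and modest facial selectivity.
   - Fallback (known chemistry, different approach): abandon the isomerisation and make the same bond by the classical oxidative β-5 phenol/propenylphenol coupling. 4′,7-Di-O-benzyl-(+)-taxifolin (BnBr/K2CO3, regioisomers separated) is coupled with (E)-coniferyl alcohol using Ag2O in benzene/acetone. The quinone methide is closed by 3′-O to give the trans-dihydrobenzofuran, and H2/Pd-C then removes the benzyl groups. The C-2′/C-6′ regioisomers and the diastereomers are separated by RP-HPLC.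

2. **Step 1.**
   - Risks: incomplete discrimination between the phenols and 9-OH, or some 5-O-acylation.
   - Fallback: change from selective to global masking. Make the 3,7,4″,9-tetraacetate (Ac2O/pyridine, 5-OH left chelated) and run step 2 under steric rather than hydrogen-bond control. Finish by acid methanolysis, which also equilibrates C-2 of the dihydrobenzofuran to trans.

3. **Step 3.**
   - Risks: flavanonol epimerisation or oxidation, or quinone-methide opening of the dihydrobenzofuran during acyl removal.
   - Fallback: change the masking chemistry. Carry the two phenols as fluoride-labile silyl ethers (TBS on the phenoxides) from step 1, so the last step is Et3N·3HF desilylation rather than acyl transfer.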